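**Strategy.** The cyclohexane ring is closed early by joining C-1, the carbon that carries the geminal methyl groups, to the C-2 methylene in an intramolecular enolate–epoxide alkylation (carotenoid locants). The step exploits two features of the carbocycle. C-1 is alpha to the ring-fusion alkene carbon C-6, which can be a ketone enolisable only at C-1, because C-5 is the fully substituted O-bearing carbon. C-2 is adjacent to the C-3 carbinol, so C-2/C-3 can be a chiral terminal epoxide. One operation gives the quaternary centre, the six-membered ring and the C-3 alcohol. The precursor is an acyclic alpha-silyloxy isopropyl ketone; the dihydrofuran ring and C-8 arise later from the ketone through acetylide addition, anti-SN2′ reduction and allenol cyclisation.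

Key step: step 5

Remark on notation: C-1 carries the two methyl groups, C-2 is the adjacent CH2, C-3 the ring carbinol, C-5 the O-bearing ring-fusion carbon, C-6 the ring-fusion alkene carbon, C-7 the alkene CH and C-8 the O-bearing CH of the dihydrofuran. In benzofuran numbering these are C-4, C-5, C-6, C-7a, C-3a, C-3 and C-2.

Assumption: the glycidyl triflate 2 is used as a freshly prepared cold solution.

Step 1
Reactants: 1 (R)-glycidol
Product: 2 (S)-glycidyl trifluoromethanesulfonate
Conditions: Tf2O, 2,6-lutidine, CH2Cl2, −78 °C; cold filtration, solution used at once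
Reagents that add atoms: trifluoromethanesulfonic anhydride, O=S(=O)(OS(=O)(=O)C(F)(F)F)C(F)(F)F
Why: O-sulfonylation of the primary alcohol leaves the stereocentre untouched (the descriptor changes from R to S only because the CH2OTf arm now outranks the ring CH2) and gives an electrophile that is displaced at CH2–OTf much faster than the epoxide is opened.

Step 2
Reactants: 3 (2S,5S)-2-tert-butyl-5-methyl-1,3-dioxolan-4-one; 2 (S)-glycidyl trifluoromethanesulfonate
Product: 5 (2S,5R)-2-tert-butyl-5-methyl-5-{[(2R)-oxiran-2-yl]methyl}-1,3-dioxolan-4-one, via lithium enolate 4 (not isolated)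
Conditions: LiN(iPr)2 (LDA), THF, −78 °C; then 2, −78 → −40 °C
Reagents that add atoms: none
Why: Enolate alkylation with self-regeneration of the lactic acid stereocentre should place the electrophile anti to the tert-butyl group of the acetal, which sets the quaternary C-5 (R) with retention, while direct SN2 at the triflate carbon carries the epoxide stereocentre (future C-3) over unchanged.

Step 3
Reactants: 5 (2S,5R)-2-tert-butyl-5-methyl-5-{[(2R)-oxiran-2-yl]methyl}-1,3-dioxolan-4-one
Product: 7 (4R)-4-hydroxy-2,4-dimethyl-5-[(2R)-oxiran-2-yl]pentan-3-one, via lithium hemiketal alkoxide 6 (not isolated)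
Conditions: i-PrLi (1.05 equiv), THF/pentane, −78 °C; AcOH, −78 °C; then aq. NaHCO3
Reagents that add atoms: isopropyllithium, [Li]C(C)C
Why: Single addition of an organolithium to the non-enolisable lactone-type carbonyl should give a tetrahedral adduct that is stable at low temperature and collapses on work-up to the alpha-hydroxy ketone with loss of pivalaldehyde, the epoxide being inert to the organolithium at −78 °C without a Lewis acid.

Step 4
Reactants: 7 (4R)-4-hydroxy-2,4-dimethyl-5-[(2R)-oxiran-2-yl]pentan-3-one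
Product: 8 (4R)-2,4-dimethyl-5-[(2R)-oxiran-2-yl]-4-(triethylsilyloxy)pentan-3-one
Conditions: Et3SiOTf, 2,6-lutidine, CH2Cl2, −78 °C
Reagents that add atoms: triethylsilyl trifluoromethanesulfonate, CC[Si](CC)(CC)OS(=O)(=O)C(F)(F)F
Why: Silylation of the tertiary alcohol under buffered low-temperature conditions spares the epoxide and blocks O-5, so that in the next step only carbon can attack the epoxide.

Step 5
Reactants: 8 (4R)-2,4-dimethyl-5-[(2R)-oxiran-2-yl]-4-(triethylsilyloxy)pentan-3-one
Product: 10 (4S,6R)-4-hydroxy-2,2,6-trimethyl-6-(triethylsilyloxy)cyclohexan-1-one, via lithium enolate 9 (not isolated)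
Conditions: LiN(iPr)2 (LDA, 1.2 equiv), THF, −78 °C; then −78 → 25 °C; AcOH quench
Reagents that add atoms: none
Why: Deprotonation can occur only at the isopropyl methine (C-5 is fully substituted), so the tetrasubstituted lithium enolate 9 forms regiospecifically and its carbon C-1 opens the terminal epoxide at the primary carbon C-2 in an intramolecular SN2 reaction, creating the C-1–C-2 bond and the quaternary gem-dimethyl centre. The closest known reaction type is the base-mediated epoxy-ketone cyclisation, the intramolecular alkylation of a ketone enolate by an epoxide. The cyclohexanone closes in the 6-(enolendo) mode with endo opening of the epoxide; the alternative five-membered closure at C-3 would be a 5-(enolendo) process, which the ring-closure rules for enolates disfavour, and would need attack at the more hindered secondary carbon. No stereocentre is created: C-3 keeps the configuration of the epoxide because its C–O bond is not broken (R in 8 becomes S in 10 only by a change of priorities) and C-5 is carried through, which fixes O-3 trans to O-5. The step needs C- over O-alkylation and attack at C-2 over C-3; the lithium counter-ion in tetrahydrofuran, the primary nature of C-2 and the silyl cap on O-5 should secure this.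

Step 6
Reactants: 11 (2E)-3-methylpent-2-en-4-yn-1-ol
Product: 12 tert-butyldimethyl{[(2E)-3-methylpent-2-en-4-yn-1-yl]oxy}silane
Conditions: TBSCl, imidazole, CH2Cl2, 0 → 25 °C
Reagents that add atoms: tert-butyldimethylsilyl chloride, CC(C)(C)[Si](C)(C)Cl
Why: Standard silylation of a primary allylic alcohol gives an ether that should withstand the organolithium and zerovalent-palladium steps and is removed later together with the triethylsilyl group.

Step 7
Reactants: 10 (4S,6R)-4-hydroxy-2,2,6-trimethyl-6-(triethylsilyloxy)cyclohexan-1-one; 12 tert-butyldimethyl{[(2E)-3-methylpent-2-en-4-yn-1-yl]oxy}silane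
Product: 15 (1R,2R,4S)-1-[(3E)-5-(tert-butyldimethylsilyloxy)-3-methylpent-3-en-1-yn-1-yl]-2,6,6-trimethyl-2-(triethylsilyloxy)cyclohexane-1,4-diyl dimethyl biscarbonate, via lithium acetylide 13 (not isolated), via dilithium dialkoxide 14 (not isolated)
Conditions: 12, n-BuLi, THF, −78 °C; 10, LiN(SiMe3)2 (1.05 equiv), THF, −78 °C, then the acetylide solution (1.5 equiv), −78 → 0 °C; then ClCO2Me (4 equiv), 0 → 25 °C
Reagents that add atoms: methyl chloroformate, COC(=O)Cl
Why: 1,2-Addition of a lithium acetylide to a non-enolisable ketone and O-acylation of both alkoxides; in the chair with O-3 equatorial the C-5 silyloxy group and one C-1 methyl are axial, so the slim nucleophile should attack C-6 axially and anti to the alpha C–O bond, placing the alkynyl group trans to O-5 and the new O-6 cis to O-5.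

Step 8
Reactants: 15 (1R,2R,4S)-1-[(3E)-5-(tert-butyldimethylsilyloxy)-3-methylpent-3-en-1-yn-1-yl]-2,6,6-trimethyl-2-(triethylsilyloxy)cyclohexane-1,4-diyl dimethyl biscarbonate
Product: 16 (1S,3R)-4-[(Sa,3E)-5-(tert-butyldimethylsilyloxy)-3-methylpenta-1,3-dien-1-ylidene]-3,5,5-trimethyl-3-(triethylsilyloxy)cyclohexyl methyl carbonate
Conditions: Pd(OAc)2 (5 mol %), PBu3 (5 mol %), HCO2NH4 (2 equiv), THF, 25–40 °C
Reagents that add atoms: none
Why: Palladium-catalysed hydrogenolysis of a propargylic carbonate: zerovalent palladium formed in situ should displace the tertiary carbonate in anti-SN2′ fashion at C-8, and formate-derived hydride is then transferred with retention, so that H-8 ends anti to the departed O-6 and C-9 lies on the face of O-5 (Sa axis), while the non-activated secondary carbonate at C-3 is left alone.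

Step 9
Reactants: 16 (1S,3R)-4-[(Sa,3E)-5-(tert-butyldimethylsilyloxy)-3-methylpenta-1,3-dien-1-ylidene]-3,5,5-trimethyl-3-(triethylsilyloxy)cyclohexyl methyl carbonate
Product: 17 (1S,3R)-3-hydroxy-4-[(Sa,3E)-5-hydroxy-3-methylpenta-1,3-dien-1-ylidene]-3,5,5-trimethylcyclohexyl methyl carbonate
Conditions: Bu4NF/AcOH (1:1, 3 equiv), THF, 0 → 25 °C
Reagents that add atoms: none
Why: Buffered fluoride should cleave the tertiary triethylsilyl and the primary tert-butyldimethylsilyl ether without touching the methyl carbonate or isomerising the vinylallene.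

Step 10
Reactants: 17 (1S,3R)-3-hydroxy-4-[(Sa,3E)-5-hydroxy-3-methylpenta-1,3-dien-1-ylidene]-3,5,5-trimethylcyclohexyl methyl carbonate
Product: 18 methyl (2R,6S,7aR)-2-[(2E)-4-hydroxybut-2-en-2-yl]-4,4,7a-trimethyl-2,4,5,6,7,7a-hexahydro-1-benzofuran-6-yl carbonate
Conditions: AgNO3 (20 mol %), CaCO3, acetone, 25 °C, dark
Reagents that add atoms: none
Why: Silver-catalysed 5-endo cycloisomerisation of an alpha-hydroxyallene: O-5 attacks the activated C-7=C-8 bond in the plane of C-1–C-6–C-5, which converts the allene axis into the C-8 stereocentre (8R, side chain trans to the C-5 methyl), and protodemetalation leaves the C-6=C-7 alkene.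

Step 11
Reactants: 18 methyl (2R,6S,7aR)-2-[(2E)-4-hydroxybut-2-en-2-yl]-4,4,7a-trimethyl-2,4,5,6,7,7a-hexahydro-1-benzofuran-6-yl carbonate
Product: 20 {(2E)-3-[(2R,6S,7aR)-6-(methoxycarbonyloxy)-4,4,7a-trimethyl-2,4,5,6,7,7a-hexahydro-1-benzofuran-2-yl]but-2-en-1-yl}triphenylphosphonium bromide, via allylic bromide 19 (not isolated)
Conditions: CBr4 (1.2 equiv), PPh3 (1.2 equiv), 2,6-lutidine (0.2 equiv), CH2Cl2, −20 °C; then PPh3 (1.5 equiv), 25 °C
Reagents that add atoms: carbon tetrabromide, BrC(Br)(Br)Br; triphenylphosphine, c1ccc(cc1)P(c1ccccc1)c1ccccc1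
Why: Appel bromination of the only free (primary allylic) alcohol under buffered acid-free conditions followed by SN2 quaternisation of triphenylphosphine should give the allylic phosphonium salt without ionising the doubly allylic C-8–O bond.

Step 12
Reactants: 20 {(2E)-3-[(2R,6S,7aR)-6-(methoxycarbonyloxy)-4,4,7a-trimethyl-2,4,5,6,7,7a-hexahydro-1-benzofuran-2-yl]but-2-en-1-yl}triphenylphosphonium bromide; 21 (2E,4E,6E)-2,7-dimethylocta-2,4,6-trienedial
Product: 22 methyl (2R,6S,7aR)-2-[(2E,4E,6E,8E,10E)-6,11-dimethyl-12-oxododeca-2,4,6,8,10-pentaen-2-yl]-4,4,7a-trimethyl-2,4,5,6,7,7a-hexahydro-1-benzofuran-6-yl carbonate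
Conditions: 21 (3 equiv), 1,2-epoxybutane, EtOH, 70 °C; then n-heptane, 80 °C (Z → E equilibration at C-11)
Reagents that add atoms: none
Why: Wittig reaction of the semi-stabilised allylic ylide, generated under neutral conditions with 1,2-epoxybutane as hydrogen bromide trap, with an excess of the symmetrical dialdehyde should give the mono-olefination product, whose hindered 11Z isomer equilibrates thermally to the all-E polyene.

Step 13
Reactants: 22 methyl (2R,6S,7aR)-2-[(2E,4E,6E,8E,10E)-6,11-dimethyl-12-oxododeca-2,4,6,8,10-pentaen-2-yl]-4,4,7a-trimethyl-2,4,5,6,7,7a-hexahydro-1-benzofuran-6-yl carbonate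
Product: 24 (2R,6S,7aR)-2-[(2E,4E,6E,8E,10E)-12-hydroxy-6,11-dimethyldodeca-2,4,6,8,10-pentaen-2-yl]-4,4,7a-trimethyl-2,4,5,6,7,7a-hexahydro-1-benzofuran-6-ol, via hydroxy carbonate 23 (not isolated)
Conditions: NaBH4, MeOH/THF, 0 °C; then K2CO3, MeOH, 25 °C
Reagents that add atoms: none
Why: Chemoselective 1,2-reduction of the conjugated aldehyde and base-catalysed transesterification of the methyl carbonate should free both hydroxyl groups under conditions that do not ionise the acid-labile furanoid ether.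

**Compound list**

1 | (R)-glycidol, (2R)-oxiran-2-ylmethanol | OC[C@@H]1CO1 | starting material
2 | (S)-glycidyl trifluoromethanesulfonate | O=S(=O)(OC[C@@H]1CO1)C(F)(F)F | intermediate
3 | (2S,5S)-2-tert-butyl-5-methyl-1,3-dioxolan-4-one (cis) | C[C@@H]1O[C@H](C(C)(C)C)OC1=O | starting material
4 | lithium enolate of 3, (2S)-configured acetal carbon | CC1=C(O[Li])O[C@@H](C(C)(C)C)O1 | intermediate
5 | (2S,5R)-2-tert-butyl-5-methyl-5-{[(2R)-oxiran-2-yl]methyl}-1,3-dioxolan-4-one | C[C@]1(C[C@@H]2CO2)O[C@H](C(C)(C)C)OC1=O | intermediate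
6 | lithium alkoxide of the cyclic hemiketal from 5 and isopropyllithium (hemiketal carbon undefined) | C[C@]1(C[C@@H]2CO2)O[C@H](C(C)(C)C)OC1(O[Li])C(C)C | intermediate
7 | (4R)-4-hydroxy-2,4-dimethyl-5-[(2R)-oxiran-2-yl]pentan-3-one | C[C@@](O)(C[C@@H]1CO1)C(=O)C(C)C | intermediate
8 | (4R)-2,4-dimethyl-5-[(2R)-oxiran-2-yl]-4-(triethylsilyloxy)pentan-3-one | C[C@@](O[Si](CC)(CC)CC)(C[C@@H]1CO1)C(=O)C(C)C | intermediate
9 | lithium enolate of 8 (tetrasubstituted, enolate carbon = C-1) | C[C@@](O[Si](CC)(CC)CC)(C[C@@H]1CO1)C(O[Li])=C(C)C | intermediate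
10 | (4S,6R)-4-hydroxy-2,2,6-trimethyl-6-(triethylsilyloxy)cyclohexan-1-one (O-3 trans to O-5) | O=C1C(C)(C)C[C@H](O)C[C@@]1(C)O[Si](CC)(CC)CC | intermediate
11 | (2E)-3-methylpent-2-en-4-yn-1-ol | C#C/C(C)=C/CO | starting material
12 | tert-butyldimethyl{[(2E)-3-methylpent-2-en-4-yn-1-yl]oxy}silane | C#C/C(C)=C/CO[Si](C)(C)C(C)(C)C | intermediate
13 | lithium acetylide of 12 | [Li]C#C/C(C)=C/CO[Si](C)(C)C(C)(C)C | intermediate
14 | dilithium dialkoxide of the (1R,2R,4S)-1-alkynylcyclohexane-1,4-diol (O-6 cis to O-5, alkynyl trans to O-5) | [Li]O[C@@]1(C#C/C(C)=C/CO[Si](C)(C)C(C)(C)C)C(C)(C)C[C@H](O[Li])C[C@@]1(C)O[Si](CC)(CC)CC | intermediate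
15 | (1R,2R,4S)-1-[(3E)-5-(tert-butyldimethylsilyloxy)-3-methylpent-3-en-1-yn-1-yl]-2,6,6-trimethyl-2-(triethylsilyloxy)cyclohexane-1,4-diyl dimethyl biscarbonate | COC(=O)O[C@@]1(C#C/C(C)=C/CO[Si](C)(C)C(C)(C)C)C(C)(C)C[C@H](OC(=O)OC)C[C@@]1(C)O[Si](CC)(CC)CC | intermediate
16 | (1S,3R)-4-[(Sa,3E)-5-(tert-butyldimethylsilyloxy)-3-methylpenta-1,3-dien-1-ylidene]-3,5,5-trimethyl-3-(triethylsilyloxy)cyclohexyl methyl carbonate (C-9 on the face of O-5) | CC(=C\CO[Si](C)(C)C(C)(C)C)/C=[C@]=C1C(C)(C)C[C@H](OC(=O)OC)C[C@@]1(C)O[Si](CC)(CC)CC | intermediate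
17 | (1S,3R)-3-hydroxy-4-[(Sa,3E)-5-hydroxy-3-methylpenta-1,3-dien-1-ylidene]-3,5,5-trimethylcyclohexyl methyl carbonate | CC(=C\CO)/C=[C@]=C1C(C)(C)C[C@H](OC(=O)OC)C[C@@]1(C)O | intermediate
18 | methyl (2R,6S,7aR)-2-[(2E)-4-hydroxybut-2-en-2-yl]-4,4,7a-trimethyl-2,4,5,6,7,7a-hexahydro-1-benzofuran-6-yl carbonate | OC/C=C(\C)[C@H]1C=C2C(C)(C)C[C@H](OC(=O)OC)C[C@@]2(C)O1 | intermediate
19 | methyl (2R,6S,7aR)-2-[(2E)-4-bromobut-2-en-2-yl]-4,4,7a-trimethyl-2,4,5,6,7,7a-hexahydro-1-benzofuran-6-yl carbonate | BrC/C=C(\C)[C@H]1C=C2C(C)(C)C[C@H](OC(=O)OC)C[C@@]2(C)O1 | intermediate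
20 | {(2E)-3-[(2R,6S,7aR)-6-(methoxycarbonyloxy)-4,4,7a-trimethyl-2,4,5,6,7,7a-hexahydro-1-benzofuran-2-yl]but-2-en-1-yl}triphenylphosphonium bromide | c1ccccc1[P+](c1ccccc1)(c1ccccc1)C/C=C(\C)[C@H]1C=C2C(C)(C)C[C@H](OC(=O)OC)C[C@@]2(C)O1.[Br-] | intermediate
21 | (2E,4E,6E)-2,7-dimethylocta-2,4,6-trienedial | O=C/C(C)=C/C=C/C=C(\C)C=O | starting material
22 | methyl (2R,6S,7aR)-2-[(2E,4E,6E,8E,10E)-6,11-dimethyl-12-oxododeca-2,4,6,8,10-pentaen-2-yl]-4,4,7a-trimethyl-2,4,5,6,7,7a-hexahydro-1-benzofuran-6-yl carbonate | CC(/C=C/C=C(\C)[C@H]1C=C2C(C)(C)C[C@H](OC(=O)OC)C[C@@]2(C)O1)=C\C=C\C=C(/C)C=O | intermediate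
23 | methyl (2R,6S,7aR)-2-[(2E,4E,6E,8E,10E)-12-hydroxy-6,11-dimethyldodeca-2,4,6,8,10-pentaen-2-yl]-4,4,7a-trimethyl-2,4,5,6,7,7a-hexahydro-1-benzofuran-6-yl carbonate | CC(/C=C/C=C(\C)[C@H]1C=C2C(C)(C)C[C@H](OC(=O)OC)C[C@@]2(C)O1)=C\C=C\C=C(/C)CO | intermediate
24 | (2R,6S,7aR)-2-[(2E,4E,6E,8E,10E)-12-hydroxy-6,11-dimethyldodeca-2,4,6,8,10-pentaen-2-yl]-4,4,7a-trimethyl-2,4,5,6,7,7a-hexahydro-1-benzofuran-6-ol (3S,5R,8R in carotenoid locants) | CC(/C=C/C=C(\C)[C@H]1C=C2C(C)(C)C[C@H](O)C[C@@]2(C)O1)=C\C=C\C=C(/C)CO | target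

**Step count.** Total: 13 steps. Longest linear sequence: 12 steps (steps 1–5 and 7–13, from (R)-glycidol); step 6 is a one-step side branch.

**The three steps most likely to fail**

Step 5 (key step). The enolate oxygen instead of carbon may open the epoxide at C-3 to give a five-membered enol ether. Alternatively the silyl group may migrate from O-5 to the enolate oxygen, after which the liberated alkoxide opens the epoxide; carbon–carbon bond formation at the fully substituted enolate carbon may also simply be too slow. The fallback sets out from 8 and returns at 10 by replacing the epoxide with a primary iodide. The epoxide is opened at its primary carbon with MgI2 (Et2O, −40 °C) to the iodohydrin (4R,6R)-6-hydroxy-7-iodo-2,4-dimethyl-4-(triethylsilyloxy)heptan-3-one F1. The carbinol is capped with Me3SiCl/imidazole to give (4R,6R)-7-iodo-2,4-dimethyl-4-(triethylsilyloxy)-6-(trimethylsilyloxy)heptan-3-one F2. The potassium enolate (KN(SiMe3)2, THF, −78 → 0 °C) is alkylated by the iodide in a 6-(enolendo)-exo-tet closure to (4S,6R)-2,2,6-trimethyl-6-(triethylsilyloxy)-4-(trimethylsilyloxy)cyclohexan-1-one F3. K2CO3 in MeOH then removes only the trimethylsilyl group and gives 10.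

Step 7. The acetylide may fail to add to the doubly neopentyl carbonyl (recovery of 10), or the very hindered tertiary alkoxide may escape acylation. The fallback sets out from 10 and returns at 15 by adding the smallest alkyne first and building the enyne afterwards. Ethynylmagnesium bromide with CeCl3 (THF, −78 → 0 °C) should give (1R,2R,4S)-1-ethynyl-2,6,6-trimethyl-2-(triethylsilyloxy)cyclohexane-1,4-diol F4. Sonogashira coupling (Pd(PPh3)2Cl2, CuI, i-Pr2NH) with tert-butyl{[(2E)-3-iodobut-2-en-1-yl]oxy}dimethylsilane F5 (from but-2-yn-1-ol by hydrostannation, iodinolysis and silylation) builds (1R,2R,4S)-1-[(3E)-5-(tert-butyldimethylsilyloxy)-3-methylpent-3-en-1-yn-1-yl]-2,6,6-trimethyl-2-(triethylsilyloxy)cyclohexane-1,4-diol F6. The isolated diol is then converted into 15 with LiN(SiMe3)2 (2.2 equiv) and ClCO2Me.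

Step 10. The ring has to flip into the conformer that places O-5 in the plane of the allene (three syn-axial substituents), so the cyclisation may be slow. Silver-promoted isomerisation of the vinylallene or re-ionisation of the doubly allylic C-8–O bond with loss of configuration could then compete. The fallback sets out from 17 and returns at 18 through an electrophile-driven closure. 5-Endo iodoetherification with N-iodosuccinimide (CH2Cl2, −20 °C) should give methyl (2S,6S,7aR)-2-[(2E)-4-hydroxybut-2-en-2-yl]-3-iodo-4,4,7a-trimethyl-2,4,5,6,7,7a-hexahydro-1-benzofuran-6-yl carbonate F7 with the same sense of axis-to-centre transfer (the descriptor at C-2 changes only through the iodine). The vinylic iodide is then replaced by hydrogen (Pd(OAc)2, PPh3, HCO2Na, DMF, 40 °C) to give 18.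

**Further compounds**

F1 | step 5 | (4R,6R)-6-hydroxy-7-iodo-2,4-dimethyl-4-(triethylsilyloxy)heptan-3-one | C[C@@](O[Si](CC)(CC)CC)(C[C@@H](O)CI)C(=O)C(C)C
F2 | step 5 | (4R,6R)-7-iodo-2,4-dimethyl-4-(triethylsilyloxy)-6-(trimethylsilyloxy)heptan-3-one | C[C@@](O[Si](CC)(CC)CC)(C[C@@H](O[Si](C)(C)C)CI)C(=O)C(C)C
F3 | step 5 | (4S,6R)-2,2,6-trimethyl-6-(triethylsilyloxy)-4-(trimethylsilyloxy)cyclohexan-1-one | O=C1C(C)(C)C[C@H](O[Si](C)(C)C)C[C@@]1(C)O[Si](CC)(CC)CC
F4 | step 7 | (1R,2R,4S)-1-ethynyl-2,6,6-trimethyl-2-(triethylsilyloxy)cyclohexane-1,4-diol | O[C@@]1(C#C)C(C)(C)C[C@H](O)C[C@@]1(C)O[Si](CC)(CC)CC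
F5 | step 7 | tert-butyl{[(2E)-3-iodobut-2-en-1-yl]oxy}dimethylsilane | C/C(I)=C\CO[Si](C)(C)C(C)(C)C
F6 | step 7 | (1R,2R,4S)-1-[(3E)-5-(tert-butyldimethylsilyloxy)-3-methylpent-3-en-1-yn-1-yl]-2,6,6-trimethyl-2-(triethylsilyloxy)cyclohexane-1,4-diol | O[C@@]1(C#C/C(C)=C/CO[Si](C)(C)C(C)(C)C)C(C)(C)C[C@H](O)C[C@@]1(C)O[Si](CC)(CC)CC
F7 | step 10 | methyl (2S,6S,7aR)-2-[(2E)-4-hydroxybut-2-en-2-yl]-3-iodo-4,4,7a-trimethyl-2,4,5,6,7,7a-hexahydro-1-benzofuran-6-yl carbonate | OC/C=C(\C)[C@H]1C(I)=C2C(C)(C)C[C@H](OC(=O)OC)C[C@@]2(C)O1
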